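| setting | elm | cedar | alder | ochre | amber | green | violet | grey |
|---|---|---|---|---|---|---|---|---|
| substrate | 1.2 M | 2.2 M | 1.6 M | 1.6 M | 1.0 M | 1.6 M | 1.0 M | 1.6 M |
| coupling partner | 1.28 M | 1.28 M | 1 M | 0.400 M | 1.28 M | 0.600 M | 2.00 M | 1.28 M |
| remark | run made earlier | run made earlier | run made earlier |  |  |  |  |  |
| time |  |  |  | 40 h | 40 h | 40 h | 40 h | 40 h |

| run | time / h | target / % | substrate / % |
|---|---|---|---|
| elm | 1.00 | 16.7 | 78.7 |
| elm | 3.00 | 35.9 | 54.7 |
| elm | 6.00 | 55.6 | 38.0 |
| elm | 8.00 | 64.8 | 30.5 |
| elm | 12.0 | 74.8 | 21.5 |
| elm | 15.0 | 80.5 | 17.3 |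
| elm | 20.0 | 84.5 | 14.2 |
| cedar | 1.00 | 14.9 | 80.1 |
| cedar | 3.00 | 30.9 | 61.8 |
| cedar | 6.00 | 43.2 | 51.4 |
| cedar | 8.00 | 48.6 | 46.8 |
| cedar | 12.0 | 54.3 | 44.7 |
| cedar | 15.0 | 55.6 | 42.8 |
| cedar | 20.0 | 56.3 | 42.0 |
| alder | 1.50 | 17.3 | 77.7 |
| alder | 3.00 | 27.7 | 65.4 |
| alder | 6.00 | 41.0 | 52.6 |
| alder | 10.0 | 51.7 | 45.6 |
| alder | 20.0 | 58.9 | 39.1 |

(standard deviation of a reading: 0.5 percentage points)

- a reading or a percentage of target counts all its forms, free or not

- ranking by amount of target, in percent of the substrate charged, from high to low, at 40 h (ochre / amber / green / violet / grey)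
- the amount of target, in percent of the substrate charged of the flask you put first, at 40 h
- the amount of target, in percent of the substrate charged of the flask you put last, at 40 h

**Counting decades.** Work in decades: one decade is a power of ten in a ratio. Start with the main step, in which substrate and coupling partner give target at rate k·c(substrate)·c(coupling partner). Both fall together, so their difference, the gap, stays as charged. The charge that is smaller is the limiting reagent. The logarithm of c(excess)/c(limiting) then climbs steadily with time. Put substrate readings into that climb. Cedar at 6.00 h gives 0.206 /M/h, and alder at 6.00 h gives 0.216 /M/h. I use their mean as k, 0.211 /M/h.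

**The ceilings.** Run to its end, the main step turns the limiting charge into target. Violet and amber have a ceiling of 100 %, grey 80.0 %, green 37.5 % and ochre 25.0 %.

**Finite time.** The decade count is k × gap × time / 2.3, the climb of the logarithm over a run. Violet has 3.67 decades. Its ratio starts at 0.301 on the log scale, so it ends near 3.97. That leaves about 0.0107 % of violet's substrate. Amber has 1.03 decades, fewer than violet, so amber keeps about 2.22 %. Ochre has 4.40 decades, more than violet, so on the main step I put ochre close to its ceiling.

**The hold-up.** Target plus substrate falls short of the charge. In elm the shortfall is 9.4 percentage points at 3.00 h. At the last readings of the three runs it averages 1.7 points. I take that off, which gives 98.3 % for violet and 23.3 % for ochre.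

**The forecast.** It gives violet > amber > grey > green > ochre, the same order as mine, with 99 % and 24.7 %. Both figures stand above mine. It reads the shortfall as “a transient holding species that releases target”, while I keep it.

**The result.** The flasks give violet > amber > grey > green > ochre, with 98.6 % and 24.1 %, so the forecast holds. Violet kept 0.0112 % substrate. Of violet's target, 96.5 % stood as crystals, and beside the target stood 1.37 % of isomer of the product.

    substrate + coupling partner → target (k = 0.210 /M/h)
    crystals ⇌ target, rate k2*(cs2 - [target]) while solid is left; crystals form when [target] > cs2 (solubility = 21.0 mM, k = 0.740 /h)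
    target ⇌ isomer of the product (K = 0.650, k = 1.00 /h)

**The neighbour.** Take violet with 0.80 M of coupling partner, which is now the limiting reagent. Its count is 0.734 decades, fewer than violet's 3.67. The log ratio climbs from 0.0969 to 0.831. That leaves 4.33 % of the partner's own charge and 23.5 % of the substrate. The neighbour flask held 4.4 % of its coupling partner and 24 % of its substrate, with target at 74.9 %.

(Readings and results stem from a simulated flask for an exercise, and the scatter is random.)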